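**Plan**
1. Enabling feature: ring B (C1' bridge carbon, C2'–OH, C3'–CH3, C4'–OH, C5'–butanoyl, C6'–OH) is the aromatic enol of a cyclised 3,5,7-triketo ester. Its lactone form is a 4-hydroxy-2-pyranone: pyranone C2 = C6', C3 = C1', C4 = C2', C5 = C3', C6 = C4', side-chain CH2 = C5'.
2. Cuts, in order: the two O–benzyl bonds on ring A; C5'–C6' of ring B (Claisen recyclisation); bridge CH2–C3 of the pyranone (reductive alkylation by a ring A aldehyde); CH2–CO of the 2-oxopentyl chain; lactone O–C2 and C5–C6 of the pyranone; on ring A the formyl, O-methyl and pentanoyl bonds.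
3. Forward: the pyranone ring is closed first (steps 1–2) and its 6-methyl group acylated (step 3). Ring A is elaborated from 2-methylphloroglucinol (steps 4–7). The halves are joined through the CH2 bridge (step 8), ring B is formed last from the pyranone (step 9), and hydrogenolysis ends the route (step 10).
4. Stereochemistry: the target has no stereocentre; the labile centres of open-chain intermediates vanish on enolisation or aromatisation.

Key step: step 9

Remark: acylphloroglucinol and hydroxypyranone units are drawn as their aromatic enol tautomers. Ring A is numbered C1 (pentanoyl) to C6 and ring B C1' (bridge) to C6'.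

**Step 1**
Reactants: 1 methyl 3-oxopentanoate; 2 N-methoxy-N-methylacetamide
Product: 4 methyl 4-methyl-3,5-dioxohexanoate, via dilithium dienolate 3 (not isolated)
Conditions: LiN(iPr)2 (2.2 equiv), THF, −78 to 0 °C; then 2 (1.0 equiv), −78 to 0 °C; aq. HCl
Reagents that add atoms: none
Why: γ-Acylation of a β-keto ester dianion by a Weinreb amide is reliable because the chelated tetrahedral adduct persists until the acidic quench, so the more acidic diketo ester neither protonates unreacted dianion nor is acylated again; the C4 centre formed is racemic and labile and is lost in step 2.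

**Step 2**
Reactants: 4 methyl 4-methyl-3,5-dioxohexanoate
Product: 5 4-hydroxy-5,6-dimethylpyran-2-one
Conditions: DBU (1.5 equiv), toluene, reflux; then aq. HCl
Reagents that add atoms: none
Why: DBU-mediated lactonisation of a 3,5-diketo ester (6-exo-trig O-acylation of the C5 enolate on the methyl ester with loss of methanol) is the standard entry to 4-hydroxy-2-pyranones and is driven by formation of the stabilised vinylogous carboxylate.

**Step 3**
Reactants: 5 4-hydroxy-5,6-dimethylpyran-2-one (2.1 equiv); 6 methyl butanoate
Product: 8 4-hydroxy-5-methyl-6-(2-oxopentyl)pyran-2-one, via dilithium pyranone dianion 7 (not isolated)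
Conditions: LiN(iPr)2 (4.3 equiv), THF–DMPU, −78 to −20 °C; then 6 (1.0 equiv), −78 to 0 °C; 1 M HCl
Reagents that add atoms: none
Why: Claisen acylation of the pyranone dianion occurs at the 6-CH2 carbanion, the vinylogous position of the 4-oxido-2-pyranone, and the second equivalent of dianion takes up the acidic proton of the product so that the ester is fully consumed.

**Step 4**
Reactants: 9 2-methylphloroglucinol (2-methylbenzene-1,3,5-triol); 10 pentanoyl chloride
Product: 11 1-(2,4,6-trihydroxy-3-methylphenyl)pentan-1-one
Conditions: AlCl3 (3.5 equiv), PhNO2–CH2Cl2, 0 to 60 °C; ice/HCl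
Reagents that add atoms: none
Why: Friedel–Crafts C-acylation of the electron-rich triol goes to either of its two equivalent free ring carbons and stops after one acyl group because the hydrogen-bonded ketone deactivates the ring.

**Step 5**
Reactants: 11 1-(2,4,6-trihydroxy-3-methylphenyl)pentan-1-one
Product: 12 1-(2,6-dihydroxy-4-methoxy-3-methylphenyl)pentan-1-one
Conditions: Me2SO4 (1.0 equiv), K2CO3 (1.0 equiv), acetone, rt
Reagents that add atoms: dimethyl sulfate, COS(=O)(=O)OC
Why: Williamson O-methylation with one equivalent of a hard methylating agent and a weak base should take place at the hydroxyl para to the ketone, which is the most acidic and the only one not flanked by the carbonyl and its hydrogen bond, while C-methylation is avoided.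

**Step 6**
Reactants: 12 1-(2,6-dihydroxy-4-methoxy-3-methylphenyl)pentan-1-one
Product: 14 2,4-dihydroxy-6-methoxy-5-methyl-3-pentanoylbenzaldehyde, via α-chloro ether 13 (not isolated)
Conditions: Cl2CHOMe (1.5 equiv), TiCl4 (3 equiv), CH2Cl2, −10 °C to rt; then ice/1 M HCl
Reagents that add atoms: dichloromethyl methyl ether, COC(Cl)Cl; water, O
Why: Rieche formylation attacks the single unsubstituted ring carbon, which is activated by an ortho hydroxyl, an ortho methoxy and a para hydroxyl group, and unlike a Vilsmeier reagent it should not condense with the ortho-hydroxyaryl ketone to a chromone.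

**Step 7**
Reactants: 14 2,4-dihydroxy-6-methoxy-5-methyl-3-pentanoylbenzaldehyde
Product: 15 2,4-bis(benzyloxy)-6-methoxy-5-methyl-3-pentanoylbenzaldehyde
Conditions: BnBr (2.6 equiv), K2CO3 (4 equiv), Bu4NI (cat.), DMF, 60 °C
Reagents that add atoms: benzyl bromide, BrCc1ccccc1
Why: Williamson benzylation of the two chelated phenols in DMF gives ethers that shut off quinone methide formation from ring A in the basic steps ahead and that can later be removed by hydrogenolysis without touching the methyl ether.

**Step 8**
Reactants: 15 2,4-bis(benzyloxy)-6-methoxy-5-methyl-3-pentanoylbenzaldehyde; 8 4-hydroxy-5-methyl-6-(2-oxopentyl)pyran-2-one (1.1 equiv)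
Product: 17 3-{[2,4-bis(benzyloxy)-6-methoxy-5-methyl-3-pentanoylphenyl]methyl}-4-hydroxy-5-methyl-6-(2-oxopentyl)pyran-2-one, via arylidene pyrandione 16 (not isolated)
Conditions: L-proline (20 mol %), Hantzsch ester (diethyl 2,6-dimethyl-1,4-dihydropyridine-3,5-dicarboxylate, 1.3 equiv), EtOH–CH2Cl2, 40 °C
Reagents that add atoms: none
Why: Organocatalytic three-component reductive alkylation (proline-mediated Knoevenagel condensation at the acidic C3 of the 4-hydroxypyranone, then conjugate hydride transfer from the Hantzsch ester to arylidene 16) is established for 4-hydroxy-2-pyranones and 4-hydroxycoumarins, and C3 is far more acidic than the side-chain methylene, so the bridge carbon should be attached there only.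

**Step 9**
Reactants: 17 3-{[2,4-bis(benzyloxy)-6-methoxy-5-methyl-3-pentanoylphenyl]methyl}-4-hydroxy-5-methyl-6-(2-oxopentyl)pyran-2-one
Product: 19 1-[2,6-bis(benzyloxy)-3-[(3-butanoyl-2,4,6-trihydroxy-5-methylphenyl)methyl]-4-methoxy-5-methylphenyl]pentan-1-one, via open-chain triketo ester 18 (not isolated)
Conditions: Mg(OMe)2 (8 equiv), MeOH, reflux, argon; then cold 1 M HCl
Reagents that add atoms: none
Why: Methoxide adds to the lactone carbonyl C2 and the C6 enolate leaves, giving the magnesium chelate of triketo ester 18; the doubly activated methylene between the butanoyl carbonyl and the former C6 carbonyl then attacks the ester carbonyl, methoxide is expelled, and the cyclohexanetrione enolises to ring B with the new C5'–C6' bond. The closest known reaction type is the Mg(OMe)2-mediated Claisen (Dieckmann-like) recyclisation of 6-(2-oxoalkyl)-4-hydroxy-2-pyranones and 3,5,7-triketo esters to acylphloroglucinols. Ring B closes by a 6-exo-trig C-acylation. No stereocentre is created, and the two labile centres of 18 disappear on aromatisation. The step needs Claisen over aldol folding and C- over O-acylation: the aldol carbon alpha to the ester already carries the bridge CH2, so its adduct would be quaternary, could not aromatise and reverts; the only other aromatisable aldol would need the singly activated alpha-carbon of the propyl ketone; O-acylation merely returns 17. Chelation by divalent magnesium holds the chain folded and protects the β-dicarbonyl units from retro-Claisen cleavage, and the benzyl ethers on ring A prevent loss of the bridge through a quinone methide.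

**Step 10**
Reactants: 19 1-[2,6-bis(benzyloxy)-3-[(3-butanoyl-2,4,6-trihydroxy-5-methylphenyl)methyl]-4-methoxy-5-methylphenyl]pentan-1-one
Product: 20 1-[3-[(3-butanoyl-2,4,6-trihydroxy-5-methylphenyl)methyl]-2,6-dihydroxy-4-methoxy-5-methylphenyl]pentan-1-one (CNP0228890.0)
Conditions: H2 (1 atm), 10% Pd/C, EtOAc, rt
Reagents that add atoms: none
Why: Catalytic hydrogenolysis cleaves the two aryl benzyl ethers under neutral conditions, which avoids acid- or base-induced exchange of the diarylmethane bridge between two free polyphenol rings, and the hydrogen-bonded aryl ketones and the methyl ether should not be reduced.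

**Compound list**
1 | methyl 3-oxopentanoate | CCC(=O)CC(=O)OC | starting material
2 | N-methoxy-N-methylacetamide | CON(C)C(C)=O | starting material
3 | dilithium dienolate of methyl 3-oxopentanoate (formed in situ) | [Li+].[Li+].COC([O-])=CC([O-])=CC | intermediate
4 | methyl 4-methyl-3,5-dioxohexanoate (racemic, labile centre) | COC(=O)CC(=O)C(C)C(C)=O | intermediate
5 | 4-hydroxy-5,6-dimethylpyran-2-one | Cc1oc(=O)cc(O)c1C | intermediate
6 | methyl butanoate | CCCC(=O)OC | starting material
7 | dilithium dianion of 4-hydroxy-5,6-dimethylpyran-2-one (formed in situ) | [Li+].[Li+].C=C1OC([O-])=CC([O-])=C1C | intermediate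
8 | 4-hydroxy-5-methyl-6-(2-oxopentyl)pyran-2-one | CCCC(=O)Cc1oc(=O)cc(O)c1C | intermediate
9 | 2-methylphloroglucinol (2-methylbenzene-1,3,5-triol) | Cc1c(O)cc(O)cc1O | starting material
10 | pentanoyl chloride | CCCCC(=O)Cl | starting material
11 | 1-(2,4,6-trihydroxy-3-methylphenyl)pentan-1-one | CCCCC(=O)c1c(O)cc(O)c(C)c1O | intermediate
12 | 1-(2,6-dihydroxy-4-methoxy-3-methylphenyl)pentan-1-one | CCCCC(=O)c1c(O)cc(OC)c(C)c1O | intermediate
13 | 1-{3-[chloro(methoxy)methyl]-2,6-dihydroxy-4-methoxy-5-methylphenyl}pentan-1-one (racemic, formed in situ) | CCCCC(=O)c1c(O)c(C(Cl)OC)c(OC)c(C)c1O | intermediate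
14 | 2,4-dihydroxy-6-methoxy-5-methyl-3-pentanoylbenzaldehyde | CCCCC(=O)c1c(O)c(C=O)c(OC)c(C)c1O | intermediate
15 | 2,4-bis(benzyloxy)-6-methoxy-5-methyl-3-pentanoylbenzaldehyde | CCCCC(=O)c1c(OCc2ccccc2)c(C=O)c(OC)c(C)c1OCc1ccccc1 | intermediate
16 | 3-{[2,4-bis(benzyloxy)-6-methoxy-5-methyl-3-pentanoylphenyl]methylidene}-5-methyl-6-(2-oxopentyl)pyran-2,4-dione (alkene geometry undefined, formed in situ) | CCCCC(=O)c1c(OCc2ccccc2)c(C)c(OC)c(C=C2C(=O)OC(CC(=O)CCC)=C(C)C2=O)c1OCc1ccccc1 | intermediate
17 | 3-{[2,4-bis(benzyloxy)-6-methoxy-5-methyl-3-pentanoylphenyl]methyl}-4-hydroxy-5-methyl-6-(2-oxopentyl)pyran-2-one | CCCCC(=O)c1c(OCc2ccccc2)c(C)c(OC)c(Cc2c(O)c(C)c(CC(=O)CCC)oc2=O)c1OCc1ccccc1 | intermediate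
18 | methyl 2-{[2,4-bis(benzyloxy)-6-methoxy-5-methyl-3-pentanoylphenyl]methyl}-4-methyl-3,5,7-trioxodecanoate (stereoisomer and tautomer mixture, magnesium chelate in situ) | CCCCC(=O)c1c(OCc2ccccc2)c(C)c(OC)c(CC(C(=O)OC)C(=O)C(C)C(=O)CC(=O)CCC)c1OCc1ccccc1 | intermediate
19 | 1-[2,6-bis(benzyloxy)-3-[(3-butanoyl-2,4,6-trihydroxy-5-methylphenyl)methyl]-4-methoxy-5-methylphenyl]pentan-1-one | CCCCC(=O)c1c(OCc2ccccc2)c(C)c(OC)c(Cc2c(O)c(C)c(O)c(C(=O)CCC)c2O)c1OCc1ccccc1 | intermediate
20 | 1-[3-[(3-butanoyl-2,4,6-trihydroxy-5-methylphenyl)methyl]-2,6-dihydroxy-4-methoxy-5-methylphenyl]pentan-1-one | CCCCC(=O)c1c(O)c(C)c(OC)c(Cc2c(O)c(C)c(O)c(C(=O)CCC)c2O)c1O | target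

**Step count and risks**
Total steps: 10. Longest linear sequence: 7 steps (steps 4 to 10, from 9).

Steps most likely to fail:

Step 8. Condensation at the doubly ortho-substituted formyl group may be slow, and a second pyranone may add to the arylidene intermediate before hydride transfer. The fallback sets out from 15 and changes the electrophile. NaBH4 in MeOH–THF at 0 °C should reduce only the formyl group, since the ketone is shielded by two ortho benzyloxy groups, to the benzylic alcohol 1-[2,6-bis(benzyloxy)-3-(hydroxymethyl)-4-methoxy-5-methylphenyl]pentan-1-one F1. Its benzylic cation is stabilised by two ortho and one para alkoxy groups. Under catalytic Sc(OTf)3 or TsOH in MeNO2 at 50 °C it should alkylate C3 of pyranone 8 (dehydrative Friedel–Crafts-type benzylation, known for 4-hydroxypyranones and 4-hydroxycoumarins). This comes back to the route at 17.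

Step 9. Methanolysis of the hindered, fully substituted lactone may be incomplete, or retro-Claisen fragmentation of the opened chain may outrun C-acylation. The fallback sets out from 9 and joins two preformed rings instead of building ring B. Friedel–Crafts acylation of 9 with butanoyl chloride and AlCl3 should give 1-(2,4,6-trihydroxy-3-methylphenyl)butan-1-one F2. Its single free ring carbon is then benzylated reductively by aldehyde 15 with Et3SiH and TFA in CH2Cl2 at 0 °C (acid-mediated hydroxyalkylation followed by ionic hydrogenation of the carbinol or quinone methide). This comes back to the route at 19.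

Step 3. Proton transfer from the enolisable ester to the carbanion may quench the dianion and stall the acylation. The fallback sets out from 5 and uses an aldol addition followed by oxidation. Dianion 7 is treated with butanal at −78 °C, where addition to the aldehyde should be faster than proton transfer, to give racemic 4-hydroxy-6-(2-hydroxypentyl)-5-methylpyran-2-one F3. Jones oxidation (CrO3, H2SO4, acetone, 0 °C) of the secondary alcohol then comes back to the route at 8.

**Further compounds**
F1 | step 8 | 1-[2,6-bis(benzyloxy)-3-(hydroxymethyl)-4-methoxy-5-methylphenyl]pentan-1-one | CCCCC(=O)c1c(OCc2ccccc2)c(CO)c(OC)c(C)c1OCc1ccccc1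
F2 | step 9 | 1-(2,4,6-trihydroxy-3-methylphenyl)butan-1-one | CCCC(=O)c1c(O)cc(O)c(C)c1O
F3 | step 3 | 4-hydroxy-6-(2-hydroxypentyl)-5-methylpyran-2-one (racemic) | CCCC(O)Cc1oc(=O)cc(O)c1C
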